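The autumn run comes first here: its charges of substrate and coupling partner are those of the new flasks, and Thursday's, Monday's, Tuesday's and Sunday's differ from it in the way things go in.

| setting | autumn | spring | dawn | Thursday's | Monday's | Tuesday's | Sunday's | Saturday's |
|---|---|---|---|---|---|---|---|---|
| substrate | 0.050 M | 0.050 M | 0.050 M | 0.050 M (fed, over 3.0 min) | 0.050 M | 0.050 M | 0.050 M | 0.050 M |
| coupling partner | 0.045 M | 0.063 M | 0.099 M | 0.0450 M | 0.0450 M (in portions, 2, over 3.0 min) | 0.0450 M (fed, over 50 s) | 0.0450 M (fed, over 3.0 min) | 0.0450 M |
| remark | run made earlier | run made earlier | run made earlier | all else is in the flask from the start; the feed brings no volume worth counting | first portion at the start, last at 3.0 min | all else is in the flask from the start; the feed brings no volume worth counting | all else is in the flask from the start; the feed brings no volume worth counting | everything together at the start |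
| time |  |  |  | 15 min | 15 min | 15 min | 15 min | 15 min |

| autumn: time / min | autumn: target / % | spring: time / min | spring: target / % | dawn: time / min | dawn: target / % |
|---|---|---|---|---|---|
| 0.667 | 39 | 1.50 | 59 | 1.00 | 74 |
| 1.00 | 42 | 3.00 | 63 | 1.33 | 77 |
| 1.50 | 46 | 5.00 | 64 | 2.00 | 81 |
| 2.50 | 51 | 6.00 | 63 | 3.00 | 80 |
| 4.00 | 49 | 8.00 | 62 | 5.00 | 81 |
| 6.00 | 48 | 10.0 | 61 | 8.00 | 79 |
| 10.0 | 46 | 12.0 | 59 | 12.0 | 80 |

(each reading ± 1.5 percentage points)

- a reading or a percentage of target counts all its forms, free or not

- the flask with the highest amount of target, in percent of the substrate charged ("all alike" if they lie within 1.5 percentage points) (Thursday's / Monday's / Tuesday's / Sunday's / Saturday's / all alike)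
- final target, as a percentage of the substrate charged, in Thursday's
- final target, as a percentage of the substrate charged, in Monday's
- final target, as a percentage of the substrate charged, in Tuesday's
- final target, as a percentage of the substrate charged, in Sunday's
- final target, as a percentage of the substrate charged, in Saturday's

Down the autumn table, target climbs to 51% at 2.50 min, then falls to 46% at 10.0 min. Read as a settling towards a balance of a reversible coupling, the last row is taken as the level. The excess over it shrinks from 5 percentage points at 2.50 min to 2 points at 6.00 min, which gives a settling half-life t½ of 2.65 min. This is a coarse reading, because those excesses stand against a scatter of 1.5 points.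

The last row also gives the apparent equilibrium quotient Q, which is [target] divided by [substrate] times [coupling partner], with each of those two taken as its charge minus target: 38.7 M⁻¹. The last rows of spring and dawn give 43.0 M⁻¹ and 67.8 M⁻¹, so Q is carried here at autumn's charge of coupling partner.

In Thursday's, Sunday's and Monday's the last addition comes at 3.0 min, which by this reading leaves 4.53 half-lives before 15 min, and the reckoning keeps 4.32% of an offset from the level. The reckoning here therefore puts the new flasks near 46%, all alike.

The forecast differs. It holds that “keeping partner dilute helps” and gives 34% for Thursday's, 55% for Monday's, 50% for Tuesday's, 56% for Sunday's and 44% for Saturday's, with Sunday's highest.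

The flasks end at 45.7% in Thursday's, 45.8% in Monday's, 45.8% in Tuesday's, 45.8% in Sunday's and 45.8% in Saturday's: all alike.

    substrate + coupling partner ⇌ target (K = 60.0 M⁻¹, k = 29.0 M⁻¹ min⁻¹)
    crystals ⇌ target, rate k2*(cs2 - [target]) while solid is left; crystals form when [target] > cs2 (solubility = 23.0 mM, k = 5.70 min⁻¹)
    coupling partner ⇌ dormant form (K = 0.580, k = 0.150 min⁻¹)

In Sunday's, coupling to target had half of its turnover up to 15 min done by 1.69 min, earlier than the step to dormant form, which reached that mark at 3.10 min. Sunday's held 47.3% target, 1.34% crystals counted in it, at 7.50 min, and 45.8% target with 0% crystals at 15.0 min. Q reckoned from Sunday's end is 38.3 M⁻¹. With 0.030 M of substrate in a flask otherwise like Sunday's, the autumn Q gives 53.0%, and that flask ends at 52.7%.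

All runs come from a simulation with constants of no real substance.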